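**Retrosynthetic overview**
- Garcinielliptone HC ⇒ aromatic (2R)-7-isobutyryl-4,6-dihydroxy-2-(2-hydroxypropan-2-yl)-2,3-dihydrobenzofuran, by a final dearomatising double C-prenylation at C5.
- That dihydrobenzofuran ⇒ the corresponding benzofuran; C2 is set by enantioselective hydrogenation of the furan C2=C3 bond.
- Benzofuran ⇒ key C–C bond (ring C3a–C3) between two normally nucleophilic carbons: the ring carbon of 4-O-silylated phlorisobutyrophenone and the α-carbon of 3-hydroxy-3-methylbutan-2-one, used as its α-bromoketone (enolonium-type a2 synthon); cyclodehydration then closes the furan.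
- 4-O-Silyl phlorisobutyrophenone ⇒ phloroglucinol + isobutyryl chloride (Friedel–Crafts acylation, then para-selective silylation for regiocontrol).
- Ring order: benzene ring purchased → furan ring closed → furan ring reduced → carbocycle dearomatised.

Assumption: the target is the (2R) enantiomer encoded by the SMILES, drawn as its exocyclic Z-enol tautomer; the route has not been run, and conditions are by analogy to the named reaction types.

Step 1
Reactants: 1 phloroglucinol (benzene-1,3,5-triol); 2 isobutyryl chloride (2-methylpropanoyl chloride)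
Product: 3 2-methyl-1-(2,4,6-trihydroxyphenyl)propan-1-one (phlorisobutyrophenone)
Conditions: AlCl3 (3.5 equiv), PhNO2/CH2Cl2, 0 → 45 °C; then ice/aq. HCl
Reagents that add atoms: none
Why: Friedel–Crafts C-acylation of the threefold-symmetric, very electron-rich arene gives a single mono-ketone, because the aluminium-chelated acyl group deactivates the ring towards a second acylation.

Step 2
Reactants: 3 2-methyl-1-(2,4,6-trihydroxyphenyl)propan-1-one
Product: 4 1-[2,6-dihydroxy-4-(triisopropylsilyloxy)phenyl]-2-methylpropan-1-one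
Conditions: TIPSCl (1.05 equiv), imidazole (2.2 equiv), DMF, 0 °C
Reagents that add atoms: triisopropylsilyl chloride, CC(C)[Si](Cl)(C(C)C)C(C)C
Why: Silyl ether formation is selective for the 4-OH (most acidic, unhindered, not hydrogen-bonded to the ketone), and blocking it makes C3/C5 and O2/O6 pairwise equivalent, so the later furan closure can only use an oxygen ortho to the acyl group.

Step 3
Reactants: 4 1-[2,6-dihydroxy-4-(triisopropylsilyloxy)phenyl]-2-methylpropan-1-one; 5 3-hydroxy-3-methylbutan-2-one
Product: 8 1-[6-hydroxy-2-(2-hydroxypropan-2-yl)-4-(triisopropylsilyloxy)-1-benzofuran-7-yl]-2-methylpropan-1-one, via 1-bromo-3-hydroxy-3-methylbutan-2-one 6 (not isolated), via open keto-phenol 7 (not isolated)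
Conditions: 5 (1.1 equiv), Br2 (1.0 equiv), CF3CH2OH, 0 °C → rt until colourless; then 4 (1.0 equiv), K2CO3 (2.3 equiv), 0 °C → rt; then filter, PPTS (0.2 equiv), 50 °C
Reagents that add atoms: none
Why: The α-bromoketone is an enolonium (a2) equivalent, so its CH2 carbon (normally a nucleophilic enolate carbon) is joined by SN2 to the equally nucleophilic ring carbon C3 of the phenoxide, with C- over O-alkylation steered by the hydrogen-bonding fluorinated alcohol and the ketone-chelated phenoxide; the o-hydroxybenzyl ketone then cyclodehydrates through its only free flanking hydroxyl (Feist–Benary-type α-haloketone benzofuran annulation), and no stereocentre is formed.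

Step 4
Reactants: 8 1-[6-hydroxy-2-(2-hydroxypropan-2-yl)-4-(triisopropylsilyloxy)-1-benzofuran-7-yl]-2-methylpropan-1-one
Product: 9 1-[(2R)-6-hydroxy-2-(2-hydroxypropan-2-yl)-4-(triisopropylsilyloxy)-2,3-dihydro-1-benzofuran-7-yl]-2-methylpropan-1-one
Conditions: H2 (60 bar), catalyst preformed from Ru(cod)(2-methylallyl)2 (5 mol %), (S,S)-SINpEt·HBF4 (10 mol %) and KOtBu (12 mol %), toluene, 40 °C
Reagents that add atoms: none
Why: Ruthenium–NHC-catalysed asymmetric hydrogenation of 2-substituted benzofurans reduces only the furan C2=C3 bond, and face-selective cis delivery of H2 by the chiral catalyst sets C2 as R (spatially the sense of (S)-2-methyl-2,3-dihydrobenzofuran, since the carbinol substituent outranks C3; I have not confirmed which ligand antipode gives this sense, so the antipode is used if the first run shows the opposite), while the hindered hydrogen-bonded aryl ketone and the silyl ether are inert.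

Step 5
Reactants: 9 1-[(2R)-6-hydroxy-2-(2-hydroxypropan-2-yl)-4-(triisopropylsilyloxy)-2,3-dihydro-1-benzofuran-7-yl]-2-methylpropan-1-one; 10 prenyl bromide (1-bromo-3-methylbut-2-ene)
Product: 13 garcinielliptone HC [(2R,7Z)-7-(1-hydroxy-2-methylpropylidene)-2-(2-hydroxypropan-2-yl)-5,5-bis(3-methylbut-2-en-1-yl)-2,3-dihydro-1-benzofuran-4,6(5H,7H)-dione], via desilylated triol 11 (not isolated), via 5-monoprenyl phenol 12 (not isolated)
Conditions: Bu4NF (1.05 equiv), THF, 0 °C; then 10 (2.4 equiv), 10% aq. KOH, 0 °C → rt; then dilute HCl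
Reagents that add atoms: none
Why: Fluoride frees the 4-phenoxide, and the phloroglucinol-type anion is C-prenylated twice (SN2 on the allylic bromide) at C5, the only unsubstituted ring carbon, which lies between two phenoxide oxygens; the second alkylation dearomatises the ring to the acidic β-triketone (alkylative dearomatisation, as in lupulone-type prenylations), and the remote C2 stereocentre is untouched.

**Compound list**
1 | phloroglucinol (benzene-1,3,5-triol) | Oc1cc(O)cc(O)c1 | starting material
2 | isobutyryl chloride (2-methylpropanoyl chloride) | CC(C)C(Cl)=O | starting material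
3 | 2-methyl-1-(2,4,6-trihydroxyphenyl)propan-1-one | CC(C)C(=O)c1c(O)cc(O)cc1O | intermediate
4 | 1-[2,6-dihydroxy-4-(triisopropylsilyloxy)phenyl]-2-methylpropan-1-one | CC(C)C(=O)c1c(O)cc(O[Si](C(C)C)(C(C)C)C(C)C)cc1O | intermediate
5 | 3-hydroxy-3-methylbutan-2-one | CC(=O)C(C)(C)O | starting material
6 | 1-bromo-3-hydroxy-3-methylbutan-2-one | BrCC(=O)C(C)(C)O | intermediate
7 | 1-[2,6-dihydroxy-3-(3-hydroxy-3-methyl-2-oxobutyl)-4-(triisopropylsilyloxy)phenyl]-2-methylpropan-1-one | CC(C)C(=O)c1c(O)cc(O[Si](C(C)C)(C(C)C)C(C)C)c(CC(=O)C(C)(C)O)c1O | intermediate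
8 | 1-[6-hydroxy-2-(2-hydroxypropan-2-yl)-4-(triisopropylsilyloxy)-1-benzofuran-7-yl]-2-methylpropan-1-one | CC(C)C(=O)c1c(O)cc(O[Si](C(C)C)(C(C)C)C(C)C)c2cc(C(C)(C)O)oc12 | intermediate
9 | 1-[(2R)-6-hydroxy-2-(2-hydroxypropan-2-yl)-4-(triisopropylsilyloxy)-2,3-dihydro-1-benzofuran-7-yl]-2-methylpropan-1-one | CC(C)C(=O)c1c(O)cc(O[Si](C(C)C)(C(C)C)C(C)C)c2c1O[C@@H](C(C)(C)O)C2 | intermediate
10 | prenyl bromide (1-bromo-3-methylbut-2-ene) | CC(C)=CCBr | starting material
11 | 1-[(2R)-4,6-dihydroxy-2-(2-hydroxypropan-2-yl)-2,3-dihydro-1-benzofuran-7-yl]-2-methylpropan-1-one | CC(C)C(=O)c1c(O)cc(O)c2c1O[C@@H](C(C)(C)O)C2 | intermediate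
12 | 1-[(2R)-4,6-dihydroxy-2-(2-hydroxypropan-2-yl)-5-(3-methylbut-2-en-1-yl)-2,3-dihydro-1-benzofuran-7-yl]-2-methylpropan-1-one | CC(C)C(=O)c1c(O)c(CC=C(C)C)c(O)c2c1O[C@@H](C(C)(C)O)C2 | intermediate
13 | garcinielliptone HC, (2R,7Z)-7-(1-hydroxy-2-methylpropylidene)-2-(2-hydroxypropan-2-yl)-5,5-bis(3-methylbut-2-en-1-yl)-2,3-dihydro-1-benzofuran-4,6(5H,7H)-dione | CC(C)=CCC1(CC=C(C)C)C(=O)C2=C(O[C@@H](C(C)(C)O)C2)/C(=C(/O)C(C)C)C1=O | target

**Step count**
Total step count: 5. Longest linear sequence: 5 steps from phloroglucinol.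

**Steps most likely to fail, with fallbacks**

Step 3 (most at risk). The phenoxide may alkylate on oxygen and then close onto the isobutyryl ketone, or the tertiary carbinol may be lost under the acid stage. The fallback sets out from 4 and returns at 8, making the ring carbon the electrophile instead. N-Iodosuccinimide in MeCN at 0 °C gives 1-[2,6-dihydroxy-3-iodo-4-(triisopropylsilyloxy)phenyl]-2-methylpropan-1-one F1. Sonogashira coupling of F1 with commercial 2-methylbut-3-yn-2-ol (PdCl2(PPh3)2, CuI, Et3N, DMF, rt) gives 1-[2,6-dihydroxy-3-(3-hydroxy-3-methylbut-1-yn-1-yl)-4-(triisopropylsilyloxy)phenyl]-2-methylpropan-1-one F2. On warming to 60 °C in the same copper/amine medium, F2 closes 5-endo-dig through the only free flanking hydroxyl to give 8, with no acid involved.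

Step 4. The hindered, highly functionalised benzofuran may hydrogenate slowly or with low ee. The fallback sets out from 7 (isolated by stopping step 3 before the acid stage) and returns at 9. Asymmetric transfer hydrogenation of the α-hydroxy ketone with RuCl(p-cymene)[TsDPEN] (whichever enantiomer gives the 2S carbinol) and HCO2H/Et3N gives 1-[3-[(2S)-2,3-dihydroxy-3-methylbutyl]-2,6-dihydroxy-4-(triisopropylsilyloxy)phenyl]-2-methylpropan-1-one F3. Mitsunobu cyclodehydration (PPh3, DIAD, THF, 0 °C) then lets the neighbouring phenol displace the activated secondary hydroxyl with inversion, giving 9 with the 2R configuration. Here the stereocentre comes from ketone reduction and SN2 etherification rather than arene hydrogenation.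

Step 5. O-Prenylation may compete, or the reaction may stall at the monoprenyl stage. The fallback sets out from 9 and returns at 13. Compound 9 is desilylated with Bu4NF and 11 is isolated. Compound 11 is then prenylated through a π-allyl palladium electrophile instead of the bromide: Pd(PPh3)4 (5 mol %), commercial prenyl acetate (2.2 equiv), Cs2CO3, THF, 50 °C. The soft ring-carbon nucleophile attacks the unsubstituted terminus of the dimethylallyl–palladium complex, giving 12 and then 13. Compound 12 can be isolated and resubmitted if the second alkylation is slow. No new compounds are made.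

**Further compounds**
F1 | step 3 | 1-[2,6-dihydroxy-3-iodo-4-(triisopropylsilyloxy)phenyl]-2-methylpropan-1-one | CC(C)C(=O)c1c(O)cc(O[Si](C(C)C)(C(C)C)C(C)C)c(I)c1O
F2 | step 3 | 1-[2,6-dihydroxy-3-(3-hydroxy-3-methylbut-1-yn-1-yl)-4-(triisopropylsilyloxy)phenyl]-2-methylpropan-1-one | CC(C)C(=O)c1c(O)cc(O[Si](C(C)C)(C(C)C)C(C)C)c(C#CC(C)(C)O)c1O
F3 | step 4 | 1-[3-[(2S)-2,3-dihydroxy-3-methylbutyl]-2,6-dihydroxy-4-(triisopropylsilyloxy)phenyl]-2-methylpropan-1-one | CC(C)C(=O)c1c(O)cc(O[Si](C(C)C)(C(C)C)C(C)C)c(C[C@H](O)C(C)(C)O)c1O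
F0 | step 5 | none | none
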